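35.9 % of the substrate charged stands as target in the ash flask at 3.00 d, and the question is what can still be won from it.

all flasks: free catalyst 2.2 mol%

| flask | substrate | impurity | remark | time |
|---|---|---|---|---|
| ash | 1 M | 8 mM | the very flask that is asked about, followed so far |  |
| alder | 1.5 M | 8 mM | run made earlier |  |
| flask | 1.0 M | 8.0 mM |  | 3.0 d |

ash run (percent of the substrate charged)

| time / d | target / % | substrate / % |
|---|---|---|
| 0.250 | 27.1 | 7.6 |
| 0.833 | 35.8 | 6.2 |
| 1.25 | 35.7 | 6.5 |
| 2.00 | 36.0 | 7.1 |
| 3.00 | 35.9 | 6.7 |

alder run (percent of the substrate charged)

| time / h | target / % | substrate / % |
|---|---|---|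
| 4.00 | 22.6 | 7.6 |
| 8.00 | 30.1 | 6.8 |
| 15.0 | 34.9 | 6.9 |
| 25.0 | 35.5 | 7.2 |
| 48.0 | 36.4 | 6.9 |

(each reading ± 0.3 percentage points)

- red: at 3.0 d add substrate, 50.0 % of the amount charged, then wait 20 h
- grey: at 3.0 d take out 90 % of the target then present, then wait 20 h
- violet: change nothing and wait 20 h more
- green: at 3.0 d add free catalyst, 50.0 % of the amount charged, then wait 20 h

- target, in percent of the substrate first charged, at 3.0 d
- the option that brings most further target ("none" if no option brings more than 2 percentage points) (red / grey / violet / green / none)
- target present, with what was taken out counted in, in percent of the substrate first charged, after red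
- target present, with what was taken out counted in, in percent of the substrate first charged, after green

- what is taken out of target is counted as made
- additions bring no volume worth counting

Read the target columns first. In the ash run the target stops moving from 0.833 d on, and in the alder run from 25.0 h on. The last two readings average 35.9 % in ash and 35.9 % in alder, though the catalyst charge is 22.0 mM in ash and 33.0 mM in alder.

Now read the substrate column: it holds near 6.90 %, so 57.2 % sits in something you don't read.

I take the target figure as the end share 35.9 %, the part of the material in the flask that stands as target once it stops moving; this is thermodynamic control.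

How fast is that share reached? The ash run read 35.8 % at 0.833 d, a time about as long as the 20 h each option waits, so I reckon the options with any new gap closed. That is an estimate, since a new gap starts from another state than the start of the run.

My reckoning for ash is therefore this. Violet and green leave the share at 35.9 %. Red gives 53.9 %. Grey takes out 32.4 %, and the rest splits anew to a total of 56.7 %, the most.

The forecast gives 35.9 %, 53.7 % and 36 % and picks grey, since the runs “points to equilibrium”.

The ash flask gives 35.9 % and best option grey: grey adds 20 percentage points, red adds 18 points and reaches 53.6 %, and green stays at 35.9 %.

    substrate ⇌ target (K = 5.50, k = 0.680 h⁻¹)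
    target + free catalyst ⇌ isomer of the product + free catalyst, rate k2*[free catalyst]*[target] forward; the back reaction follows from the equilibrium constant (K = 1.60, k = 0.530 M⁻¹ h⁻¹)
    isomer of the product + free catalyst ⇌ substrate + free catalyst, rate k3*[free catalyst]*[isomer of the product] forward; the back reaction follows from the equilibrium constant (k = 34.0 M⁻¹ h⁻¹)
    free catalyst + impurity → spent catalyst (k = 110 M⁻¹ h⁻¹)

In the ash flask at 3.00 d, the isomer of the product holds 57.5 %, the impurity stands at 0 % of its charge, and 36.4 % of the catalyst is spent catalyst. Take a neighbouring flask, charged with 8.8 mol% of free catalyst. The end share reckons 35.9 % of target for it. In that neighbouring flask, 90.9 % of the catalyst is free catalyst at 3.00 d, the substrate stands at 6.54 %, and the target stands at 35.9 %.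

(The runs were computed with made-up constants, noise included.)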